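The data stem from a simulated flask from invented constants; the scatter is artificial.

The beta run is a close neighbour of the eta flask: it holds the same partner charge, 0.200 M, with twice the substrate of eta, and its last reading, at 4.1 h, was 0.0356 M of target. What that says about eta is the dispute here.

| flask | substrate | partner | time |
|---|---|---|---|
| gamma | 0.100 M | 0.100 M |  |
| delta | 0.0500 M | 0.0500 M |  |
| alpha | 0.200 M | 0.100 M |  |
| beta | 0.100 M | 0.200 M |  |
| eta | 0.0500 M | 0.200 M | 4.1 h |

| run | time / h | [target] / M |
|---|---|---|
| gamma run | 0.16 | 0.0022 |
| gamma run | 0.37 | 0.0058 |
| gamma run | 0.82 | 0.0113 |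
| gamma run | 1.8 | 0.0185 |
| gamma run | 4.1 | 0.0253 |
| delta run | 0.16 | 8 × 10⁻⁴ |
| delta run | 0.37 | 0.0019 |
| delta run | 0.82 | 0.0033 |
| delta run | 1.8 | 0.0053 |
| delta run | 4.1 | 0.0093 |
| alpha run | 0.16 | 0.0051 |
| alpha run | 0.37 | 0.0113 |
| alpha run | 0.82 | 0.0203 |
| alpha run | 1.8 | 0.0308 |
| alpha run | 4.1 | 0.0382 |
| beta run | 0.16 | 0.0059 |
| beta run | 0.37 | 0.0114 |
| beta run | 0.82 | 0.0203 |
| beta run | 1.8 | 0.0307 |
| beta run | 4.1 | 0.0356 |

(standard deviation of a reading: 3 × 10⁻⁴ M)

- the exponent of [partner] in the starting rate at the charge of the gamma run (at the point where two percent of the substrate have become target)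
- the exponent of [substrate] in the starting rate at the charge of the gamma run (at the point where two percent of the substrate have become target) (one fixed amount of target, the same in the runs compared)
- target in the eta run at 4.1 h, as a share of the substrate charged

- Overall: substrate + partner -> target.
- Constant volume, constant temperature.
- "The second partner" is partner.
- An order is taken over about fifteen percent of the charge, up and down.

I reckon in one quantity, which for the gamma run is 0.295 M: the drag D, the reciprocal of the integrated second-order k·t at the last reading. With s and r the charges of substrate and partner and x the target, D = (r − s)/ln[(r − x)s/(r(s − x))], which for equal charges becomes s(s − x)/x. At a fixed time, a plain second-order flask shows one D at every charge, but these runs read 0.219 M for delta, 0.371 M for alpha and 0.410 M for beta.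

The forecast holds that k·t “falls as product rises”, so it takes 3.5 for eta and arrives at 47 %, with orders of 1 in partner and 0.95 in substrate.

I hold instead that D moves with the charges, step by step. Doubling the partner from gamma raised it by 0.115 M, more than the 0.0760 M from doubling the substrate. Eta is beta with its substrate, here the limiting reagent, stepped down by half of that substrate step, so eta should read 0.372 M. Put back through the integrated law, this gives 0.0199 M of target, or 39.9 % of the substrate charged, which is my number and not the forecast's.

The simulation ran these steps:

    substrate + partner ⇌ target (1.811 M⁻¹ h⁻¹, 0.08028 h⁻¹)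
    target + partner → side product (0.8712 M⁻¹ h⁻¹)
    2 substrate → homo dimer (1.022 M⁻¹ h⁻¹)

The eta flask gives 40.1 %, which is 6.9 percentage points below the forecast, with orders of 1.1 in partner and 1.0 in substrate, and the beta run went 2.1 times as fast as the gamma run at equal target made. The forecast's product rule stays good across delta, gamma and alpha, whose drag rises with target, and it parts at beta, with less target but more drag than alpha. The eta result reads as a drag of 0.369 M, and the same steps taken down from gamma to delta give 0.200 M, hence 0.0100 M of target at 4.1 h against a delta reading of 0.0093 M.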